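Atom labels follow lignan numbering throughout: ring A is C1–C6 (C1 bears C7, C2 bears C7', C3 and C5 bear OMe, C4 bears oxygen, C6 bears H), the saturated chain is C7–C8–C8'–C7', and the pendant ring is C1'–C6'.

## Analysis of the target

Compound 18 is an aryltetralin (2,7'-cyclolignan): ring A is fused through C1 and C2 to the chain C7–C8–C8'–C7', C8 and C8' each carry a methyl group, and C7' carries the 4'-hydroxy-3'-methoxyphenyl ring. The three stereocentres C7', C8' and C8 are contiguous and all R; the aryl group on C7' is trans to the C8' methyl and the two methyl groups are cis, so the aryl group lies on one face of the saturated ring and both methyl groups on the other. None of these centres is next to a carbonyl or other acidifying group, so none can be corrected by equilibration and each has to be set kinetically. The sensitive groups are the two phenols and the electron-rich rings (oxidation, electrophilic substitution) and the doubly benzylic C7'–H, which must not be ionised again once it is set. The synthesis is hard because C8 and C8' bear plain methyl groups with no heteroatom to steer a reagent, because the diarylmethine C7' is crowded by the C3 methoxy group and must be made as one enantiomer, and because ring A is fully substituted except for C6. The strategy rests on two features: C7' is para to the 4'-hydroxyl, so it can be the exocyclic carbon of a para-quinone methide, and C8'–C8 can be the CH=C(CH3) unit of a trisubstituted alkene attached through C7 to C1 of ring A. Since C1 and C2 are neighbours on ring A, these two reactive ends are held at the distance of a six-membered ring, and the alkene geometry can encode the 7',8'-trans relation.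

## Retrosynthetic reasoning

**18 back to 17.** No skeletal bond is cut in the first move. The C7–H and C8–H bonds and the free 4-hydroxyl of 18 are traced back to the C7=C8 double bond and the benzyl ether of dihydronaphthalene 17. This leaves C8 to be derived from the C8' centre next to it, and a ring-A-conjugated alkene is exactly what a cation–olefin ring closure leaves behind. The forward reaction must add both hydrogens syn, from the face away from the C8' methyl, so that the C8 methyl ends up cis to it.

**17 back to 14 (through 15 and 16).** The C7'–C8' bond is cut. It joins two stereocentres, and it is the one bond of the ring that can be formed between a strongly stabilised cationic carbon (C7', as the quinone methide 15) and a neutral π-nucleophile. Cutting C7'–C2 instead would ask a flanked, fully substituted ring-A carbon to act as a Friedel–Crafts nucleophile. Cutting C8–C8' would need carbonyl handles that must later be reduced to methyl. The gain is large: one ring, one skeletal bond and two stereocentres arise from carbinol 14, whose own stereocentre is irrelevant because it is lost on ionisation. The forward step must choose one face of C7' (catalyst) and fix C8' relative to it (alkene geometry), and cation 16 must lose its proton from C7.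

**14 back to 9 and 11 (through 13 and 12).** The C2–C7' bond is cut as an aryl–carbinol bond: aryllithium 12, from bromide 9, adds to aldehyde 11. The pendant ring carries its phenol as a silyl ether in 11 and 13, so that it can be unmasked afterwards without touching the benzyl ether on ring A, which stays until the end. The forward step only has to make a hindered diaryl carbinol, with no stereochemical demand.

**9 back to 5 and 8.** The C7–C8 bond is cut as a benzyl–alkenyl sp3–sp2 bond. The whole C8, C8' unit with both methyl groups and the defined geometry then comes from one small alkenyl boronate 8, and ring A comes from benzylic bromide 5. The forward cross-coupling must react at the benzylic bromide and leave the ring bromine at C2 for the later lithiation, and it must keep the alkene geometry.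

**8 back to 6; 5 back to 1; 11 back to 10.** Boronate 8 is derived through alkenyllithium 7 from bromide 6, with retention. Bromide 5 is derived by functional group changes via 4, 3 and 2 from syringaldehyde 1: the aldehyde carbon of 1 becomes C7, the ring bromine marks C2 (positions 2 and 6 of 1 are equivalent, so there is no regiochemical question), and the phenol is benzylated first. Aldehyde 11 is the silyl ether of vanillin 10.

## Alternatives that were turned down

**Alternative 1:** Photoenolisation Diels–Alder. The disconnection cuts C7'–C8' and C7–C8 together, a [4+2] transform with ring A as part of an ortho-quinodimethane. In the forward key step, irradiation of ortho-methylbenzaldehyde A1 gives the hydroxy-ortho-quinodimethane A2 by 1,5-hydrogen shift, and A2 adds to the chiral butenolide A3 to give the cis-fused lactone acetal A4.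
- In favour: two C–C bonds, the ring and the C8 and C8' centres form at once. The facial bias of A3 is a well-tried substrate control, and on this point the alternative is stronger than the chosen route, whose absolute control rests on an untested catalyst–substrate pairing. The cis ring fusion maps onto the 8,8'-cis methyl groups of 18.
- Against: A4 has a hydroxyl where the pendant aryl ring should be, and its two extra carbons are at the acid and aldehyde oxidation levels. After the cycloaddition the aryl ring must still be attached to C7' through a benzylic cation, with para regiochemistry and 7',8'-trans control still to be won. The lactone acetal carbons must then be taken down to two methyl groups (reduction of both to the alcohol level, activation of both hydroxyls, double hydride displacement). That is at least six steps after the key step, on top of a separate synthesis of the hexasubstituted A1 and a photochemical step that scales poorly.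
- Comparison: the chosen route places the aryl group and both methyl groups, at their final oxidation level, in the ring-forming step and needs one step after it.

**Alternative 2:** Spirodienone formation and dienone–phenol shift. The disconnection cuts C7–C1 and C7'–C2 through a rearrangement transform, the tetralin being seen as the ring-expanded isomer of a spiro[4.5]dienone. In the forward key step, KOt-Bu deprotonates the phenol of the open-chain mesylate A5, and the para carbon C1 displaces the mesylate to give spirodienone A6; acid then shifts C7' from C1 to C2 and gives the 4'-O-benzyl ether A7 of the target.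
- In favour: para-alkylation of 2,6-dimethoxyphenolates and dienone–phenol shifts are classical. The dienone is symmetric, so both ortho carbons give the same product. The ring-forming steps need no chiral catalyst, and on precedent they are stronger than the chosen key step.
- Against: the whole stereochemical problem is moved to the open chain. A5 already needs all three contiguous centres, including the diarylmethine, which costs a long sequence of asymmetric steps before the key step. In the acid step C7', which bears a para-alkoxyphenyl group, can leave C1 by ionisation instead of migrating in concert, which would epimerise C7' or fragment the molecule. Competing migration of C7 in place of C7' would put the aryl-bearing carbon on the wrong ring position, next to C6–H.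
- Comparison: the chosen route also closes the ring through a cation at C7', but it creates two stereocentres in that step and reaches 18 in about half the number of steps.

**Alternative 3:** Oxidative bis-enolate coupling. The disconnection cuts C8–C8'. In the forward key step, double deprotonation of the acyclic diester A8 with LiN(i-Pr)2 and oxidation with CuCl2 joins the two α-carbons and gives the tetralin diester A9.
- In favour: the C7' centre of A8 can be set beforehand by catalytic asymmetric conjugate arylation. That has better precedent for absolute control than the chosen key step.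
- Against: the coupling must give the 7',8'-trans-8,8'-cis arrangement, and nothing in A8 enforces the cis relation. The electron-transfer coupling is governed by sterics, and both new centres are α to esters and can equilibrate; each of these influences points toward the 8,8'-trans relation. Both esters must then be reduced to methyl groups (reduction, activation, reduction) and two benzyl ethers removed, four or more steps after the key step.
- Comparison: the chosen route sets 8,8'-cis by a hydrogenation under substrate control and carries the methyl groups as methyl groups from the start.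

Key step: step 10

Assumption on the chemistry: the sense of induction of TRIP in step 10 cannot be derived with certainty. Both antipodes of the acid are commercial, and the one that leads to the (7'R) product is assigned by a test reaction.

## Route

**Step 1**
Reactants: 1 syringaldehyde (4-hydroxy-3,5-dimethoxybenzaldehyde)
Product: 2 4-(benzyloxy)-3,5-dimethoxybenzaldehyde
Conditions: BnBr, K2CO3, DMF, rt
Reagents that add atoms: benzyl bromide, BrCc1ccccc1
Why: Williamson ether synthesis on the acidic phenol; the benzyl ether withstands the organolithium, fluoride and acid steps and is removed by the final hydrogenation.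

**Step 2**
Reactants: 2 4-(benzyloxy)-3,5-dimethoxybenzaldehyde
Product: 3 4-(benzyloxy)-2-bromo-3,5-dimethoxybenzaldehyde
Conditions: NBS, MeCN, rt to 50 °C, dark
Reagents that add atoms: N-bromosuccinimide, O=C1CCC(=O)N1Br
Why: Electrophilic aromatic bromination; positions 2 and 6 are the only free ones, they are equivalent, and each is ortho and para to a methoxy group. The first bromine crowds and deactivates the ring, so monobromination should stop cleanly, and no HBr is formed that could cleave the benzyl ether.

**Step 3**
Reactants: 3 4-(benzyloxy)-2-bromo-3,5-dimethoxybenzaldehyde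
Product: 4 [4-(benzyloxy)-2-bromo-3,5-dimethoxyphenyl]methanol
Conditions: NaBH4, MeOH/THF, 0 °C
Reagents that add atoms: none
Why: Hydride reduction of the aldehyde; aryl bromide and ethers are inert to NaBH4.

**Step 4**
Reactants: 4 [4-(benzyloxy)-2-bromo-3,5-dimethoxyphenyl]methanol
Product: 5 2-(benzyloxy)-4-bromo-5-(bromomethyl)-1,3-dimethoxybenzene
Conditions: PBr3, CH2Cl2, 0 °C
Reagents that add atoms: phosphorus tribromide, BrP(Br)Br
Why: Conversion of a benzylic alcohol into the bromide through its phosphite ester (SN2 by bromide); the short, cold reaction leaves the benzyl and methyl ethers untouched.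

**Step 5**
Reactants: 6 (Z)-2-bromobut-2-ene
Product: 8 2-[(E)-but-2-en-2-yl]-4,4,5,5-tetramethyl-1,3,2-dioxaborolane, via (E)-but-2-en-2-yllithium 7 (not isolated)
Conditions: t-BuLi (2 equiv), THF/Et2O, −78 °C; then 2-isopropoxy-4,4,5,5-tetramethyl-1,3,2-dioxaborolane, −78 °C to rt; then HCl in Et2O
Reagents that add atoms: 2-isopropoxy-4,4,5,5-tetramethyl-1,3,2-dioxaborolane, CC(C)OB1OC(C)(C)C(C)(C)O1
Why: Bromine–lithium exchange at an sp2 carbon goes with retention at −78 °C (the second equivalent of t-BuLi destroys the tert-butyl bromide formed), and the alkenyllithium is trapped by the borate ester (borylation). The two methyl groups stay trans; the descriptor changes from Z to E only because carbon outranks lithium and boron in the priority rules.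

**Step 6**
Reactants: 5 2-(benzyloxy)-4-bromo-5-(bromomethyl)-1,3-dimethoxybenzene; 8 2-[(E)-but-2-en-2-yl]-4,4,5,5-tetramethyl-1,3,2-dioxaborolane
Product: 9 2-(benzyloxy)-4-bromo-1,3-dimethoxy-5-[(Z)-2-methylbut-2-en-1-yl]benzene
Conditions: Pd(PPh3)4 (5 mol %), K2CO3, THF/H2O 5:1, 60 °C
Reagents that add atoms: none
Why: Suzuki–Miyaura sp3–sp2 coupling. Zerovalent palladium inserts into the benzylic C–Br bond far faster than into the ring C–Br bond, which sits between two ortho substituents on an electron-rich ring. Transmetalation and reductive elimination keep the alkene geometry, so the terminal methyl ends up cis to the benzylic CH2, which is (Z).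

**Step 7**
Reactants: 10 vanillin (4-hydroxy-3-methoxybenzaldehyde)
Product: 11 4-[(tert-butyldimethylsilyl)oxy]-3-methoxybenzaldehyde
Conditions: TBSCl, imidazole, DMF, rt
Reagents that add atoms: tert-butyldimethylsilyl chloride, CC(C)(C)[Si](C)(C)Cl
Why: Silylation of the phenol masks the acidic proton for the organolithium addition; the aryl silyl ether is later removed by fluoride without affecting the benzyl ether.

**Step 8**
Reactants: 9 2-(benzyloxy)-4-bromo-1,3-dimethoxy-5-[(Z)-2-methylbut-2-en-1-yl]benzene; 11 4-[(tert-butyldimethylsilyl)oxy]-3-methoxybenzaldehyde
Product: 13 {3-(benzyloxy)-2,4-dimethoxy-6-[(Z)-2-methylbut-2-en-1-yl]phenyl}{4-[(tert-butyldimethylsilyl)oxy]-3-methoxyphenyl}methanol as the racemate, via aryllithium 12 (not isolated)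
Conditions: n-BuLi (1.05 equiv), THF, −78 °C, 10 min; then 11, −78 to −40 °C; then AcOH
Reagents that add atoms: none
Why: Bromine–lithium exchange followed by 1,2-addition of the aryllithium to the aldehyde. Exchange at −78 °C is much faster than deprotonation of the benzylic-allylic CH2 or of the benzyl ether, and the aldehyde has no α-hydrogen. The carbinol centre is formed racemic on purpose, since it is erased in step 10.

**Step 9**
Reactants: 13 the silyl-protected diaryl carbinol
Product: 14 4-[{3-(benzyloxy)-2,4-dimethoxy-6-[(Z)-2-methylbut-2-en-1-yl]phenyl}(hydroxy)methyl]-2-methoxyphenol (racemic at the carbinol carbon)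
Conditions: TBAF (1.1 equiv), AcOH (1.1 equiv), THF, 0 °C
Reagents that add atoms: none
Why: Fluoride cleavage of the aryl silyl ether. The acetic acid buffer keeps the phenoxide from expelling the benzylic hydroxyl too early, and the product is used without long storage or acidic chromatography.

**Step 10**
Reactants: 14 the para-hydroxy diaryl carbinol
Product: 17 4-[(1R,2S)-7-(benzyloxy)-6,8-dimethoxy-2,3-dimethyl-1,2-dihydronaphthalen-1-yl]-2-methoxyphenol, via para-quinone methide 15 (not isolated), via C8 carbocation 16 (not isolated)
Conditions: TRIP [3,3'-bis(2,4,6-triisopropylphenyl)-1,1'-binaphthyl-2,2'-diyl hydrogen phosphate] (10 mol %, the antipode that gives (1R,2S)-17), 5 Å molecular sieves, toluene (0.02 M), 0 °C to rt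
Reagents that add atoms: none
Why: Proposed new method: the acid protonates the carbinol oxygen of 14 and the 4'-hydroxyl expels water to give para-quinone methide 15, which stays hydrogen-bonded (in the limit ion-paired as the 4'-hydroxy-diarylmethyl cation) to the chiral phosphate; the CH end of the alkene (C8') then adds to C7' so that the charge lands on the tertiary carbon C8 (cation 16), and the phosphate removes a benzylic C7 proton to give the ring-A-conjugated alkene of 17 and return the acid. The closest known reaction types are the acid-promoted Prins-type cation–olefin cyclization of diarylmethyl cations onto tethered alkenes and the chiral phosphoric acid catalysed enantioselective 1,6-addition to para-quinone methides made in situ from para-hydroxybenzyl alcohols; what is new is their union, with an unactivated alkene as the intramolecular nucleophile under catalyst control. The ring C7'–C2–C1–C7–C8–C8' closes in a 6-endo-trig mode with respect to the alkene. C7' is controlled by the catalyst: the phosphate bound at the quinone methide oxygen and its 2,4,6-triisopropylphenyl walls leave one face of the C7'=C1' bond open to the tethered alkene. C8' is controlled by the substrate relative to C7': in the chair-like transition state the quinoid ring is pseudoaxial to stay clear of the C3 methoxy group, and the (Z) geometry puts the C8' methyl (cis to C7) pseudoaxial on the opposite face, which gives 7',8'-trans. Site selectivity is secured because ring A has no free position within reach and the benzyl ether ring is not nucleophilic, and six- over five-membered closure is secured by the tertiary versus secondary cation. The direction of proton loss is secured by conjugation with ring A, and the alkene geometry survives until bond formation because the acid is too weak to protonate an isolated alkene.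

**Step 11**
Reactants: 17 the (1R,2S)-dihydronaphthalene
Product: 18 (-)-(7'R,8R,8'R)-4,4'-dihydroxy-3,3',5-trimethoxy-2,7'-cyclolignan
Conditions: H2 (1 atm), Pd/C (10 wt %), EtOAc/EtOH, rt
Reagents that add atoms: none
Why: Heterogeneous catalytic hydrogenation (syn addition) together with hydrogenolysis of the benzyl ether. In 17 the C7' aryl group is pseudoaxial and the trans C8' methyl is therefore pseudoaxial on the other face, directly over the neighbouring alkene carbon C8. The catalyst surface should bind C7=C8 from the face away from this allylic methyl, which places the C8 methyl cis to the C8' methyl (8R).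

## Compound list

1 | syringaldehyde (4-hydroxy-3,5-dimethoxybenzaldehyde) | COc1cc(C=O)cc(OC)c1O | starting material
2 | 4-(benzyloxy)-3,5-dimethoxybenzaldehyde | COc1cc(C=O)cc(OC)c1OCc1ccccc1 | intermediate
3 | 4-(benzyloxy)-2-bromo-3,5-dimethoxybenzaldehyde | COc1cc(C=O)c(Br)c(OC)c1OCc1ccccc1 | intermediate
4 | [4-(benzyloxy)-2-bromo-3,5-dimethoxyphenyl]methanol | COc1cc(CO)c(Br)c(OC)c1OCc1ccccc1 | intermediate
5 | 2-(benzyloxy)-4-bromo-5-(bromomethyl)-1,3-dimethoxybenzene | COc1cc(CBr)c(Br)c(OC)c1OCc1ccccc1 | intermediate
6 | (Z)-2-bromobut-2-ene (methyl groups trans) | C/C=C(\Br)C | starting material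
7 | (E)-but-2-en-2-yllithium (methyl groups trans, lithium in the place of bromine) | C/C=C(/C)[Li] | intermediate (not isolated)
8 | 2-[(E)-but-2-en-2-yl]-4,4,5,5-tetramethyl-1,3,2-dioxaborolane (methyl groups trans) | C/C=C(/C)B1OC(C)(C)C(C)(C)O1 | intermediate
9 | 2-(benzyloxy)-4-bromo-1,3-dimethoxy-5-[(Z)-2-methylbut-2-en-1-yl]benzene | C/C=C(/C)Cc1cc(OC)c(OCc2ccccc2)c(OC)c1Br | intermediate
10 | vanillin (4-hydroxy-3-methoxybenzaldehyde) | COc1cc(C=O)ccc1O | starting material
11 | 4-[(tert-butyldimethylsilyl)oxy]-3-methoxybenzaldehyde | COc1cc(C=O)ccc1O[Si](C)(C)C(C)(C)C | intermediate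
12 | {3-(benzyloxy)-2,4-dimethoxy-6-[(Z)-2-methylbut-2-en-1-yl]phenyl}lithium | C/C=C(/C)Cc1cc(OC)c(OCc2ccccc2)c(OC)c1[Li] | intermediate (not isolated)
13 | {3-(benzyloxy)-2,4-dimethoxy-6-[(Z)-2-methylbut-2-en-1-yl]phenyl}{4-[(tert-butyldimethylsilyl)oxy]-3-methoxyphenyl}methanol, racemic | C/C=C(/C)Cc1cc(OC)c(OCc2ccccc2)c(OC)c1C(O)c1ccc(O[Si](C)(C)C(C)(C)C)c(OC)c1 | intermediate
14 | 4-[{3-(benzyloxy)-2,4-dimethoxy-6-[(Z)-2-methylbut-2-en-1-yl]phenyl}(hydroxy)methyl]-2-methoxyphenol, racemic | C/C=C(/C)Cc1cc(OC)c(OCc2ccccc2)c(OC)c1C(O)c1ccc(O)c(OC)c1 | intermediate
15 | 4-({3-(benzyloxy)-2,4-dimethoxy-6-[(Z)-2-methylbut-2-en-1-yl]phenyl}methylidene)-2-methoxycyclohexa-2,5-dien-1-one (para-quinone methide, exocyclic geometry not defined) | C/C=C(/C)Cc1cc(OC)c(OCc2ccccc2)c(OC)c1C=C1C=CC(=O)C(OC)=C1 | intermediate (not isolated)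
16 | tertiary C8 carbocation: 7-(benzyloxy)-1-(4-hydroxy-3-methoxyphenyl)-6,8-dimethoxy-2,3-dimethyl-1,2,3,4-tetrahydronaphthalen-3-ylium, aryl and 2-methyl trans and configured as in 17, paired with the chiral phosphate | COc1cc([C@@H]2c3c(C[C+](C)[C@H]2C)cc(OC)c(OCc4ccccc4)c3OC)ccc1O | intermediate (not isolated)
17 | 4-[(1R,2S)-7-(benzyloxy)-6,8-dimethoxy-2,3-dimethyl-1,2-dihydronaphthalen-1-yl]-2-methoxyphenol (lignan numbering 7'R,8'S; aryl and C8' methyl trans; C7=C8 alkene) | COc1cc([C@@H]2c3c(C=C(C)[C@H]2C)cc(OC)c(OCc4ccccc4)c3OC)ccc1O | intermediate
18 | (-)-(7'R,8R,8'R)-4,4'-dihydroxy-3,3',5-trimethoxy-2,7'-cyclolignan | COc1cc([C@@H]2c3c(cc(OC)c(O)c3OC)C[C@@H](C)[C@H]2C)ccc1O | target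

## Step count and least certain steps

Total step count: 11. Longest linear sequence: 9 steps (steps 1, 2, 3, 4, 6, 8, 9, 10, 11); steps 5 and 7 are side branches.

**Step 10 (key step, labelled as a proposed new method).** Three processes may defeat it.
- Insufficient reactivity: the acid may form 15 readily, but the neutral quinone methide may be too weak an electrophile for an unactivated alkene, so that intermolecular O- or C-alkylation of phenols (oligomerisation) takes over.
- Low enantioselectivity: the alkene cannot hydrogen-bond to the phosphate, so the ion pair is oriented by one contact only.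
- Proton loss from 16 toward C8' or toward the C8 methyl, the former erasing the C8' centre.

Within the step, higher dilution, lower temperature and a more acidic N-triflyl phosphoramide on the same binaphthyl backbone (whichever enantiomer of the phosphoramide gives 17) would be tried first.

The fallback uses known chemistry and sets out from 14. An achiral acid (diphenyl phosphate, CH2Cl2, rt) promotes the same cation–olefin closure, a known reaction class, and gives the racemic trans-dihydronaphthalene F1; the relative configuration is still fixed by the (Z)-alkene. The 4'-phenol of F1 is acylated with (1S)-camphanoyl chloride, Et3N and DMAP to two diastereomeric esters, the (1R,2S)-dihydronaphthalene camphanate F2 and the (1S,2R)-dihydronaphthalene camphanate F3. F2 and F3 are separated by crystallisation or chromatography, and methanolysis of F2 (K2CO3, MeOH) comes back to the route at 17.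

**Step 11.** The risks are poor facial selectivity, since the pseudoaxial C7' aryl group shields the face opposite to the C8' methyl to some degree, and palladium-hydride migration of the double bond toward C8=C8' before reduction, which would scramble C8'.

The fallback sets out from 17 and uses a reagent that cannot migrate the alkene. Hydroboration with BH3·THF (excess, since the phenol consumes one equivalent) and oxidation with NaOH/H2O2 deliver hydrogen to C8 and oxygen to C7 syn, anti to the C8' methyl, and give the C7 alcohol F4, which is the 4-O-benzyl-7-hydroxy derivative of 18 with the 7-OH trans to the 8-methyl. Hydrogenolysis of the electron-rich benzylic C7–O bond of F4 together with the benzyl ether (H2, Pd(OH)2/C, EtOH with a trace of acid) then comes back to the route at 18.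

**Step 6.** The risks are competing oxidative addition at the ring C–Br bond, hydrolysis of the benzylic bromide by the aqueous base, and loss of geometric purity or migration of the alkene into conjugation through palladium hydrides. Any (E)-alkene would later give the 7',8'-cis series.

The fallback inverts the polarity and sets out from 5. Zinc dust, activated by LiCl in THF, inserts into the benzylic C–Br bond to give [4-(benzyloxy)-2-bromo-3,5-dimethoxybenzyl]zinc bromide F5. F5 is coupled under anhydrous Negishi conditions (Pd(PPh3)4, THF, rt) with an excess of alkenyl bromide 6 itself, which transfers its geometry by stereoretentive oxidative addition. The fallback comes back to the route at 9 and makes step 5 unnecessary.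

**Step 8.** The risks are proton transfer from the benzylic-allylic CH2 to the aryllithium during its lifetime and slow addition of the doubly ortho-substituted aryllithium to the aldehyde.

The fallback reverses the roles and sets out from 9. Aryllithium 12 is generated as before, trapped at once with the small electrophile DMF and quenched with aqueous AcOH to give 3-(benzyloxy)-2,4-dimethoxy-6-[(Z)-2-methylbut-2-en-1-yl]benzaldehyde F6. Commercial 4-bromo-2-methoxyphenol F7 is silylated (TBSCl, imidazole) to (4-bromo-2-methoxyphenoxy)(tert-butyl)dimethylsilane F8. Bromine–lithium exchange on F8 with n-BuLi gives the unhindered {4-[(tert-butyldimethylsilyl)oxy]-3-methoxyphenyl}lithium F9, and F9 adds to F6 (then AcOH) to come back to the route at 13.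

## Further compounds

F1 | step 10 | racemic trans-4-[7-(benzyloxy)-6,8-dimethoxy-2,3-dimethyl-1,2-dihydronaphthalen-1-yl]-2-methoxyphenol (1:1 mixture of the 1R,2S and 1S,2R enantiomers) | COc1cc([C@@H]2c3c(C=C(C)[C@H]2C)cc(OC)c(OCc4ccccc4)c3OC)ccc1O.COc1cc([C@H]2c3c(C=C(C)[C@@H]2C)cc(OC)c(OCc4ccccc4)c3OC)ccc1O
F2 | step 10 | (1S,4R)-camphanate ester of the 4'-phenol of the (1R,2S)-dihydronaphthalene 17 | COc1cc([C@@H]2c3c(C=C(C)[C@H]2C)cc(OC)c(OCc4ccccc4)c3OC)ccc1OC(=O)[C@@]12CC[C@@](C)(C(=O)O1)C2(C)C
F3 | step 10 | (1S,4R)-camphanate ester of the 4'-phenol of the (1S,2R)-dihydronaphthalene (enantiomer of 17) | COc1cc([C@H]2c3c(C=C(C)[C@@H]2C)cc(OC)c(OCc4ccccc4)c3OC)ccc1OC(=O)[C@@]12CC[C@@](C)(C(=O)O1)C2(C)C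
F4 | step 11 | 4-O-benzyl-7-hydroxy derivative of 18 (lignan numbering 7R,7'R,8S,8'S; 7-OH on the face of the 7'-aryl group, trans to the 8-methyl) | COc1cc([C@@H]2c3c(cc(OC)c(OCc4ccccc4)c3OC)[C@H](O)[C@@H](C)[C@H]2C)ccc1O
F5 | step 6 | [4-(benzyloxy)-2-bromo-3,5-dimethoxybenzyl]zinc bromide | COc1cc(C[Zn]Br)c(Br)c(OC)c1OCc1ccccc1
F6 | step 8 | 3-(benzyloxy)-2,4-dimethoxy-6-[(Z)-2-methylbut-2-en-1-yl]benzaldehyde | C/C=C(/C)Cc1cc(OC)c(OCc2ccccc2)c(OC)c1C=O
F7 | step 8 | 4-bromo-2-methoxyphenol | COc1cc(Br)ccc1O
F8 | step 8 | (4-bromo-2-methoxyphenoxy)(tert-butyl)dimethylsilane | COc1cc(Br)ccc1O[Si](C)(C)C(C)(C)C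
F9 | step 8 | {4-[(tert-butyldimethylsilyl)oxy]-3-methoxyphenyl}lithium | COc1cc([Li])ccc1O[Si](C)(C)C(C)(C)C
A1 | alternative 1 | 3-(benzyloxy)-2,4-dimethoxy-6-methylbenzaldehyde | Cc1cc(OC)c(OCc2ccccc2)c(OC)c1C=O
A2 | alternative 1 | [3-(benzyloxy)-2,4-dimethoxy-6-methylidenecyclohexa-2,4-dien-1-ylidene]methanol, the hydroxy-ortho-quinodimethane from A1 (enol Z by the priority rules, hydroxyl turned away from the methylidene group) | C=C1C=C(OC)C(OCc2ccccc2)=C(OC)/C1=C\O
A3 | alternative 1 | (5R)-5-{[(1R,2S,5R)-5-methyl-2-(propan-2-yl)cyclohexyl]oxy}furan-2(5H)-one | O=C1C=C[C@H](O[C@@H]2C[C@H](C)CC[C@H]2C(C)C)O1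
A4 | alternative 1 | cis-lactone-fused 7'-hydroxytetralin menthyl acetal (lactone carbonyl on C8', menthyl acetal carbon on C8, 4-O-benzyl) | O[C@H]1c2c(cc(OC)c(OCc3ccccc3)c2OC)C[C@@H]4[C@H]1C(=O)O[C@H]4O[C@@H]5C[C@H](C)CC[C@H]5C(C)C
A5 | alternative 2 | 4-[4-(benzyloxy)-3-methoxyphenyl]-4-(4-hydroxy-3,5-dimethoxyphenyl)-2,3-dimethylbutyl methanesulfonate, the three stereocentres arranged as C8, C8' and C7' of 18 | COc1cc([C@@H]([C@H](C)[C@H](C)COS(C)(=O)=O)c2cc(OC)c(O)c(OC)c2)ccc1OCc1ccccc1
A6 | alternative 2 | 1-[4-(benzyloxy)-3-methoxyphenyl]-7,9-dimethoxy-2,3-dimethylspiro[4.5]deca-6,9-dien-8-one, stereocentres arranged as in 18 | COc1cc([C@H]2[C@H](C)[C@H](C)CC23C=C(OC)C(=O)C(OC)=C3)ccc1OCc1ccccc1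
A7 | alternative 2 | 4'-O-benzyl ether of 18 | COc1cc([C@@H]2c3c(cc(OC)c(O)c3OC)C[C@@H](C)[C@H]2C)ccc1OCc1ccccc1
A8 | alternative 3 | methyl 3-[4-(benzyloxy)-3-methoxyphenyl]-3-[3-(benzyloxy)-2,4-dimethoxy-6-(3-methoxy-3-oxopropyl)phenyl]propanoate, C7' arranged as in 18 | COC(=O)CCc1cc(OC)c(OCc2ccccc2)c(OC)c1[C@H](CC(=O)OC)c1ccc(OCc2ccccc2)c(OC)c1
A9 | alternative 3 | dimethyl 7'-aryltetralin-8,8'-dicarboxylate, 7',8'-trans-8,8'-cis, both phenols as benzyl ethers | COc1cc([C@@H]2c3c(cc(OC)c(OCc4ccccc4)c3OC)C[C@@H](C(=O)OC)[C@H]2C(=O)OC)ccc1OCc1ccccc1
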